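I began from a one-step world, in which Za falls from the first minute in step with the catalyst charged, but the runs refused it: green held 48.0% of Za at 1.33 h and 22.7% at 2.50 h, while teal still held 49.0% at 2.50 h.

| setting | teal | green | ochre | zeta | epsilon |
|---|---|---|---|---|---|
| Za | 0.10 M | 0.10 M | 0.20 M | 0.10 M | 0.10 M |
| Zb | 0.10 M | 0.10 M | 0.20 M | 0.10 M | 0.10 M |
| Zc | 1.2 equiv (fed, over 2.0 h) | 1.2 equiv (fed, over 2.0 h) | 1.2 equiv (fed, over 2.0 h) | 1.20 equiv (fed, over 2.0 h) | 1.20 equiv (fed, over 2.0 h) |
| Zf | 0.35 mol% | 0.78 mol% | 0.52 mol% | 0.52 mol% | 0.52 mol% |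
| Ze | 0.21 mM | 0.21 mM | 0.21 mM | 0.21 mM | 0.21 mM |
| remark | run made earlier | run made earlier | run made earlier |  |  |
| time |  |  |  | 3.0 h | 0.80 h |

| run | time / h | Zb / % | Za / % | Zg / % |
|---|---|---|---|---|
| teal | 0.333 | 49.9 | 50.4 | 0.6 |
| teal | 0.833 | 49.6 | 50.1 | 0 |
| teal | 1.50 | 49.5 | 49.7 | 0.1 |
| teal | 2.50 | 49.4 | 49.0 | 0.3 |
| green | 0.667 | 49.8 | 49.7 | 0.1 |
| green | 1.33 | 49.3 | 48.0 | 0.9 |
| green | 2.00 | 42.8 | 35.2 | 14.1 |
| green | 2.50 | 35.3 | 22.7 | 24.5 |
| ochre | 0.333 | 49.9 | 49.7 | 0.2 |
| ochre | 0.833 | 49.7 | 48.7 | 1.5 |
| ochre | 1.50 | 41.5 | 32.3 | 15.9 |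
| ochre | 2.50 | 28.3 | 13.2 | 31.8 |

(standard deviation of a reading: 0.3 percentage points)

- Zd is single-handed; Za and Zb are mirror images of each other, charged as a racemate, each of them at the stated concentration
- percentages count the whole charge, also what has not yet gone in
- an excess is the difference of the two amounts in percent of their sum
- an excess is below zero if the other one leads

* the winner by excess of Zb over Za among what is left of the two; "neither" if no more than 2 percentage points parts them (zeta / epsilon / neither)
* excess of Zb over Za among what is left of the two at the end, zeta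
* excess of Zb over Za among what is left of the two at the end, epsilon

So I took the concentration that sets the rate to be free Zd, not the charge, and supposed that Zf turns into Zd by a first-order step of constant a while Ze takes up Zd one to one.

Green, with 0.780 mM of Zf, gave bounds on a. I put the start of its steep fall no earlier than 1.33 h, which set a at 0.236 h⁻¹ or less. Za fell faster after 2.00 h than before, and I took that steepening to hold from the start of the fall, so I judged that a line drawn back through its last two readings arrived too late, at 1.41 h, which set a at 0.223 h⁻¹ or more. I used the mean, 0.229 h⁻¹.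

For zeta, with 0.520 mM of Zf, the lag (induction period), the time at which the released fraction of Zf equals charged Ze over charged Zf, came to 2.26 h, between 2.19 h and 2.32 h. The same rule put ochre at 0.984 h, later than its reading at 0.833 h, where Za still stood at 48.7%, and teal at 4.00 h, later than its last reading. Epsilon stopped earlier than the shortest lag, so I expected an excess near zero there.

Green's last interval lost Za at 0.877 h⁻¹ with about 0.0560 M of Zc, and its selectivity factor read 2.27. I scaled that rate to zeta, with free Zd rising as a triangle from the lag. The low end of the lag and all the Zc gave a logarithmic loss of Za of 0.366, hence an excess of 10.2% as the top of my estimated bracket. The high end of the lag and the Zc which that loss leaves, 0.0744 M, gave 0.176, hence 4.92% as its bottom.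

The forecast, which held that “There is a clear induction period, and it shortens sharply with catalyst concentration”, named zeta with 3.5% for zeta (range 1% to 12%) and 0% for epsilon, so its zeta value stood below my bracket.

The winner was zeta, with 0.0673% in epsilon and 9.90% in zeta, less than the top of my bracket and more than its bottom.

    Zd + Ze → Zj (k = 244 M⁻¹ s⁻¹)
    Zc + Zd + Zb → Zd + Zh (k = 18.5 M⁻² s⁻¹)
    Zg ⇌ Zh (k = 1.52 × 10⁻⁴ s⁻¹)
    Zc + Zd + Za → Zd + Zg (k = 42.5 M⁻² s⁻¹)
    Zf → Zd (k = 6.46 × 10⁻⁵ s⁻¹)

Against my lag of 2.26 h, zeta had 0.740 h of working time up to 3.0 h, and half of its making of Zg up to then was done by 2.64 h, later than the lag, whereas epsilon stopped at 0.80 h, earlier than the lag, with 58% of its Ze still unbound. The further flask, zeta with 5.3 × 10⁻⁵ M of Ze, had by the same rule a lag of 0.469 h, shorter than zeta's, and at 3.00 h it stood at an excess of 33.6%.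

The readings come from a simulation on assumed constants; noise was put on by code.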